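**Retrosynthetic overview**

1. Target 20 comes from hydrogenolysis of tri-O-benzyl hydrogen sulfate 19, which comes from sulfation of the single free hydroxyl (O3) of 18; 18 comes from MOM ether 17, and 17 from phenol 16.
2. Feature used: ring B is a benzene ring whose only oxygen sits on C4', para to C1', and C1' is bonded to C2 of the pyranone (ring C), the electron-poor carbon β to the C4 carbonyl.
3. Key disconnection: ring B of 16 is cut at C1'–C6' and C2'–C3' into 2-ethynylchromone 12 (supplies C1' and C2') and 1-methoxy-3-silyloxybutadiene 13 (supplies C3'–C6', with its oxygen on C4').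
4. 12 comes from Sonogashira coupling and desilylation of 2-iodochromone 9, made by C2 lithiation of 3-(methoxymethoxy)chromone 7; 7 comes from 3-hydroxychromone 6, chromone 4 and acetophenone 1.
5. Ring order: ring A is bought with 1, ring C is closed in step 2, ring B is built last in step 8.

Key step: step 8

Assumption: hydrogen sulfates 19 and 20 are written as free acids, as the target is drawn; in practice both would be handled as potassium salts (cation exchange after sulfation, which also removes pyridine before the hydrogenolysis), and the acid form released on an acid resin at 0 °C only when needed.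

**Route**

Step 1
Reactants: 1 2',4',6'-trihydroxyacetophenone
Product: 2 1-[2,4-bis(benzyloxy)-6-hydroxyphenyl]ethan-1-one
Conditions: BnBr (2.1 equiv), K2CO3, DMF, rt
Reagents that add atoms: benzyl bromide, BrCc1ccccc1
Why: Williamson etherification, in which the hydroxyl chelated to the ketone is the least nucleophilic and should stay free when two equivalents of benzyl bromide are used.

Step 2
Reactants: 2 1-[2,4-bis(benzyloxy)-6-hydroxyphenyl]ethan-1-one
Product: 4 5,7-bis(benzyloxy)-4H-chromen-4-one, via enaminone 3 (not isolated)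
Conditions: Me2NCH(OMe)2, toluene, 95 °C; then 2 M HCl, CH2Cl2, 40 °C
Reagents that add atoms: N,N-dimethylformamide dimethyl acetal, COC(OC)N(C)C
Why: Condensation of the methyl ketone with the amide acetal gives the enaminone, and acid then drives conjugate addition of the free phenol with loss of dimethylamine (enaminone route to 2,3-unsubstituted chromones), closing ring C.

Step 3
Reactants: 4 5,7-bis(benzyloxy)-4H-chromen-4-one
Product: 6 5,7-bis(benzyloxy)-3-hydroxy-4H-chromen-4-one, via 2,3-epoxychromanone 5 (not isolated)
Conditions: 30% H2O2, NaOH (cat.), CH2Cl2/MeOH, 0 °C; then TsOH·H2O (cat.), CH2Cl2, rt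
Reagents that add atoms: hydrogen peroxide, OO
Why: Weitz–Scheffer nucleophilic epoxidation of the enone C2=C3 should give the necessarily cis-fused racemic epoxide, which under acid opens at C2 (cation stabilised by O1) and loses the C3 proton, so both transient stereocentres vanish in the 3-hydroxychromone.

Step 4
Reactants: 6 5,7-bis(benzyloxy)-3-hydroxy-4H-chromen-4-one
Product: 7 5,7-bis(benzyloxy)-3-(methoxymethoxy)-4H-chromen-4-one
Conditions: MOMCl, iPr2NEt, CH2Cl2, 0 °C to rt
Reagents that add atoms: chloromethyl methyl ether, COCCl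
Why: O-alkylation of the acidic enolic 3-hydroxyl (acetal protection) installs a group that is stable to base and also coordinates lithium for the next step.

Step 5
Reactants: 7 5,7-bis(benzyloxy)-3-(methoxymethoxy)-4H-chromen-4-one
Product: 9 5,7-bis(benzyloxy)-2-iodo-3-(methoxymethoxy)-4H-chromen-4-one, via 2-lithiochromone 8 (not isolated)
Conditions: LDA, THF, –78 °C; then I2, THF, –78 °C
Reagents that add atoms: iodine, II; lithium diisopropylamide, CC(C)N([Li])C(C)C (its lithium stands in 8 only)
Why: Directed lithiation–iodination, in which C2–H (sp2, next to O1 and flanked by the coordinating MOM ether) is the most acidic C–H, the amide base at –78 °C should leave ring A and the benzylic positions alone, and iodine traps the vinyllithium.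

Step 6
Reactants: 9 5,7-bis(benzyloxy)-2-iodo-3-(methoxymethoxy)-4H-chromen-4-one; 10 trimethylsilylacetylene
Product: 11 5,7-bis(benzyloxy)-3-(methoxymethoxy)-2-[(trimethylsilyl)ethynyl]-4H-chromen-4-one
Conditions: PdCl2(PPh3)2 (cat.), CuI (cat.), Et3N, THF, rt
Reagents that add atoms: none
Why: Sonogashira coupling, for which the β-iodo enone should undergo fast oxidative addition to zerovalent palladium at room temperature while the tertiary amine cannot substitute at C2.

Step 7
Reactants: 11 5,7-bis(benzyloxy)-3-(methoxymethoxy)-2-[(trimethylsilyl)ethynyl]-4H-chromen-4-one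
Product: 12 5,7-bis(benzyloxy)-2-ethynyl-3-(methoxymethoxy)-4H-chromen-4-one
Conditions: Bu4NF, AcOH, THF, 0 °C
Reagents that add atoms: none
Why: Fluoride-mediated protodesilylation of the alkynylsilane, buffered with acetic acid so that no basic nucleophile adds to the electrophilic alkyne terminus.

Step 8
Reactants: 12 5,7-bis(benzyloxy)-2-ethynyl-3-(methoxymethoxy)-4H-chromen-4-one; 13 (E)-1-methoxy-3-(trimethylsilyloxy)buta-1,3-diene
Product: 16 5,7-bis(benzyloxy)-2-(4-hydroxyphenyl)-3-(methoxymethoxy)-4H-chromen-4-one, via cyclohexadiene cycloadduct 14 (not isolated), via aryl silyl ether 15 (not isolated)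
Conditions: 13 (4 equiv), toluene, 130 °C, sealed tube; then 0.1 M HCl, THF, 0 °C
Reagents that add atoms: none
Why: Proposed new method: the closest known reaction type is the thermal Diels–Alder reaction of 1-methoxy-3-silyloxybutadienes with ynones and propiolates followed by loss of methanol to para-acylphenols, and here the activating carbonyl is one vinyl unit further away, the alkyne being conjugated to C4=O through C2=C3 of ring C. In a concerted, asynchronous (4+2) cycloaddition the diene CH2 terminus (largest HOMO coefficient) should bond to the terminal alkyne carbon (largest LUMO coefficient of the vinylogous ynone) to form C2'–C3', while the methoxy-bearing carbon bonds to the internal alkyne carbon to form C1'–C6'. Ring B is thus closed by intermolecular cycloaddition, two bonds in one step, giving 1,4-cyclohexadiene 14, which loses methanol by 1,4-elimination across C6'/C3' to aromatise to 15, and dilute acid then cleaves the aryl silyl ether. No stereocentre survives, since the C6' centre of 14 is erased on aromatisation. The step needs para rather than meta placement of the oxygen and reaction at the alkyne only: the polarisation of the alkyne should secure the first, and the tetrasubstituted, donor-flanked C2=C3 bond and the vinylogous-ester C4 carbonyl, both inert without a Lewis acid, the second.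

Step 9
Reactants: 16 5,7-bis(benzyloxy)-2-(4-hydroxyphenyl)-3-(methoxymethoxy)-4H-chromen-4-one
Product: 17 5,7-bis(benzyloxy)-2-[4-(benzyloxy)phenyl]-3-(methoxymethoxy)-4H-chromen-4-one
Conditions: BnBr, K2CO3, DMF, rt
Reagents that add atoms: benzyl bromide, BrCc1ccccc1
Why: Williamson etherification of the only free phenol, which keeps O4' distinct from the MOM-protected O3.

Step 10
Reactants: 17 5,7-bis(benzyloxy)-2-[4-(benzyloxy)phenyl]-3-(methoxymethoxy)-4H-chromen-4-one
Product: 18 5,7-bis(benzyloxy)-2-[4-(benzyloxy)phenyl]-3-hydroxy-4H-chromen-4-one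
Conditions: 1.25 M HCl in MeOH, THF, 40 °C
Reagents that add atoms: none
Why: Acid-catalysed transacetalisation with methanol removes the MOM group, while the benzyl ethers, including the one at O5, should withstand dilute acid at this temperature.

Step 11
Reactants: 18 5,7-bis(benzyloxy)-2-[4-(benzyloxy)phenyl]-3-hydroxy-4H-chromen-4-one
Product: 19 5,7-bis(benzyloxy)-2-[4-(benzyloxy)phenyl]-4-oxo-4H-chromen-3-yl hydrogen sulfate
Conditions: SO3·pyridine (excess), pyridine, 50 °C
Reagents that add atoms: sulfur trioxide–pyridine complex, O=S(=O)([O-])[n+]1ccccc1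
Why: O-sulfation with a sulfur trioxide–amine complex, which can only occur at O3 because it is the single free hydroxyl.

Step 12
Reactants: 19 5,7-bis(benzyloxy)-2-[4-(benzyloxy)phenyl]-4-oxo-4H-chromen-3-yl hydrogen sulfate
Product: 20 kaempferol 3-O-sulfate (5,7-dihydroxy-2-(4-hydroxyphenyl)-4-oxo-4H-chromen-3-yl hydrogen sulfate)
Conditions: H2 (1 atm), Pd/C, MeOH/THF, rt
Reagents that add atoms: none
Why: Catalytic hydrogenolysis of the three benzyl ethers under neutral conditions, which should leave the sulfate monoester salt and the fully substituted C2=C3 bond untouched.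

**Compound list**

1 | 2',4',6'-trihydroxyacetophenone | CC(=O)c1c(O)cc(O)cc1O | starting material
2 | 1-[2,4-bis(benzyloxy)-6-hydroxyphenyl]ethan-1-one | CC(=O)c1c(O)cc(OCc2ccccc2)cc1OCc1ccccc1 | intermediate
3 | (E)-1-[2,4-bis(benzyloxy)-6-hydroxyphenyl]-3-(dimethylamino)prop-2-en-1-one (not isolated) | CN(C)/C=C/C(=O)c1c(O)cc(OCc2ccccc2)cc1OCc1ccccc1 | intermediate
4 | 5,7-bis(benzyloxy)-4H-chromen-4-one | O=c1ccoc2cc(OCc3ccccc3)cc(OCc3ccccc3)c12 | intermediate
5 | racemic cis-fused 5,7-bis(benzyloxy)-2,3-epoxychroman-4-one, one enantiomer drawn (not isolated) | O=C1[C@@H]2O[C@@H]2Oc2cc(OCc3ccccc3)cc(OCc3ccccc3)c12 | intermediate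
6 | 5,7-bis(benzyloxy)-3-hydroxy-4H-chromen-4-one | O=c1c(O)coc2cc(OCc3ccccc3)cc(OCc3ccccc3)c12 | intermediate
7 | 5,7-bis(benzyloxy)-3-(methoxymethoxy)-4H-chromen-4-one | COCOc1coc2cc(OCc3ccccc3)cc(OCc3ccccc3)c2c1=O | intermediate
8 | 5,7-bis(benzyloxy)-2-lithio-3-(methoxymethoxy)-4H-chromen-4-one (not isolated) | [Li]c1oc2cc(OCc3ccccc3)cc(OCc3ccccc3)c2c(=O)c1OCOC | intermediate
9 | 5,7-bis(benzyloxy)-2-iodo-3-(methoxymethoxy)-4H-chromen-4-one | COCOc1c(I)oc2cc(OCc3ccccc3)cc(OCc3ccccc3)c2c1=O | intermediate
10 | trimethylsilylacetylene | C#C[Si](C)(C)C | starting material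
11 | 5,7-bis(benzyloxy)-3-(methoxymethoxy)-2-[(trimethylsilyl)ethynyl]-4H-chromen-4-one | COCOc1c(C#C[Si](C)(C)C)oc2cc(OCc3ccccc3)cc(OCc3ccccc3)c2c1=O | intermediate
12 | 5,7-bis(benzyloxy)-2-ethynyl-3-(methoxymethoxy)-4H-chromen-4-one | COCOc1c(C#C)oc2cc(OCc3ccccc3)cc(OCc3ccccc3)c2c1=O | intermediate
13 | (E)-1-methoxy-3-(trimethylsilyloxy)buta-1,3-diene | CO/C=C/C(=C)O[Si](C)(C)C | starting material
14 | racemic 5,7-bis(benzyloxy)-2-[6-methoxy-4-(trimethylsilyloxy)cyclohexa-1,4-dien-1-yl]-3-(methoxymethoxy)-4H-chromen-4-one, one enantiomer drawn (not isolated) | COCOc1c(C2=CCC(O[Si](C)(C)C)=C[C@H]2OC)oc2cc(OCc3ccccc3)cc(OCc3ccccc3)c2c1=O | intermediate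
15 | 5,7-bis(benzyloxy)-3-(methoxymethoxy)-2-[4-(trimethylsilyloxy)phenyl]-4H-chromen-4-one (not isolated) | COCOc1c(-c2ccc(O[Si](C)(C)C)cc2)oc2cc(OCc3ccccc3)cc(OCc3ccccc3)c2c1=O | intermediate
16 | 5,7-bis(benzyloxy)-2-(4-hydroxyphenyl)-3-(methoxymethoxy)-4H-chromen-4-one | COCOc1c(-c2ccc(O)cc2)oc2cc(OCc3ccccc3)cc(OCc3ccccc3)c2c1=O | intermediate
17 | 5,7-bis(benzyloxy)-2-[4-(benzyloxy)phenyl]-3-(methoxymethoxy)-4H-chromen-4-one | COCOc1c(-c2ccc(OCc3ccccc3)cc2)oc2cc(OCc3ccccc3)cc(OCc3ccccc3)c2c1=O | intermediate
18 | 5,7-bis(benzyloxy)-2-[4-(benzyloxy)phenyl]-3-hydroxy-4H-chromen-4-one | O=c1c(O)c(-c2ccc(OCc3ccccc3)cc2)oc2cc(OCc3ccccc3)cc(OCc3ccccc3)c12 | intermediate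
19 | 5,7-bis(benzyloxy)-2-[4-(benzyloxy)phenyl]-4-oxo-4H-chromen-3-yl hydrogen sulfate | O=c1c(OS(=O)(=O)O)c(-c2ccc(OCc3ccccc3)cc2)oc2cc(OCc3ccccc3)cc(OCc3ccccc3)c12 | intermediate
20 | kaempferol 3-O-sulfate | O=c1c(OS(=O)(=O)O)c(-c2ccc(O)cc2)oc2cc(O)cc(O)c12 | target

**Step count**

Total steps: 12. Longest linear sequence: 12 steps (1 to 20).

**Steps most likely to fail**

Step 8 (carries the label "Proposed new method:"). The alkyne is activated only through the C2=C3 bond and sits next to the donating 3-alkoxy group, so cycloaddition may be slower than thermal oligomerisation or hydrolysis of the diene, and 12 would then be recovered or degraded. The fallback sets out from 9 and comes back at 17. Suzuki–Miyaura coupling of the β-iodo enone 9 with 4-(benzyloxy)phenylboronic acid (OB(O)c1ccc(OCc2ccccc2)cc1; Pd(PPh3)4, K2CO3, dioxane/water, 80 °C) should attach ring B ready-made to C2 and give 17 directly, so that steps 6 to 9 are skipped; compounds outside the list: none F0.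

Step 5. The 2-lithiochromone may add to unreacted 7 or open ring C before it is trapped, and deprotonation of ring A between the two benzyloxy groups may compete. The fallback sets out from 6 and comes back at 9. It replaces deprotonation by electrophilic substitution: the 3-olate of 6 activates its ortho carbon C2, as in 3-hydroxy-4-pyranones, so I2 with Na2CO3 in aqueous THF at 0 °C should give 5,7-bis(benzyloxy)-3-hydroxy-2-iodo-4H-chromen-4-one F1. Protection of F1 with MOMCl and iPr2NEt then gives 9.

Step 3. Hydroxide or hydroperoxide may attack C2 and cleave ring C instead of epoxidising, and the epoxide may decompose before it isomerises. The fallback sets out from 4 and comes back at 6. Hypervalent-iodine α-hydroxylation of the chromone (PhI(OAc)2, KOH, MeOH, 0 °C to rt) should add methoxide at C2, oxygenate C3 and acetalise C4 to give racemic cis-5,7-bis(benzyloxy)-2,4,4-trimethoxychroman-3-ol F2. Aqueous HCl in acetone then hydrolyses the acetal and eliminates methanol from C2/C3 to give 6.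

**Further compounds**

F0 | step 8 | none | none
F1 | step 5 | 5,7-bis(benzyloxy)-3-hydroxy-2-iodo-4H-chromen-4-one | O=c1c(O)c(I)oc2cc(OCc3ccccc3)cc(OCc3ccccc3)c12
F2 | step 3 | racemic cis-5,7-bis(benzyloxy)-2,4,4-trimethoxychroman-3-ol, one enantiomer drawn | CO[C@@H]1Oc2cc(OCc3ccccc3)cc(OCc3ccccc3)c2C(OC)(OC)[C@@H]1O
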